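**Retrosynthetic overview**
1. The strategy rests on ring B carrying the C7 isopropenyl group next to the C8 carbinol (the array C12=C11–C7–C8–O). This is the retron of a type 1 carbonyl-ene reaction, so ring B (C5–C6–C7–C8–C9–C10) is cut at C7–C8 to a prenyl group on the quaternary C5 and a C8 aldehyde on the C10 arm of a finished ring A.
2. The side chain is cut last at the C3–O ester bond and at the (Z)-C2′=C3′ double bond, giving a C3 (diphenoxyphosphoryl)acetate and (R)-2-(angeloyloxy)butanal (from (R)-butane-1,2-diol and angelic acid); the 8,9-diol travels as an acetonide.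
3. The C9 oxygen comes from hydroxylation of the C8 ketone enolate and C8 is then reset with a bulky hydride. C3–O comes from a dissolving-metal reduction, the C4 methyl from enolate methylation, and the quaternary C5 from successive methyl and allyl conjugate additions.
4. Ring A is made first (organocatalytic Michael addition to methyl vinyl ketone, then aldol condensation, which sets C10). Ring B is closed second by the ene reaction, and the side chain is finished by a Z-selective olefination.

Key step: step 13

Remark: ring atoms carry eremophilane numbers (C3 ester carbon, C4/C15 and C5/C14 methyl pairs, C7 isopropenyl, C8 and C9 carbinols, C10 ring-fusion CH; side chain C1′–C6′) and β is the face of the C5 methyl; the (S)-prolinol ether is assumed, from the steric-shielding enamine model, to give (S)-3 (the antipodal catalyst would be used otherwise).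

**Route**

Step 1
Reactants: 1 4-(tert-butyldimethylsilyloxy)butanal; 2 methyl vinyl ketone
Product: 3 (S)-2-[2-(tert-butyldimethylsilyloxy)ethyl]-5-oxohexanal
Conditions: (S)-2-[methoxy(diphenyl)methyl]pyrrolidine (5 mol %), ethyl 3,4-dihydroxybenzoate (20 mol %), neat, 4 °C
Reagents that add atoms: none
Why: Enamine-catalysed Michael addition of the aldehyde to the enone, in which the diphenyl(methoxy)methyl group shields one enamine face so that the future C10 centre should form with (S) configuration while the catechol co-catalyst activates the enone by hydrogen bonding.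

Step 2
Reactants: 3 (S)-2-[2-(tert-butyldimethylsilyloxy)ethyl]-5-oxohexanal
Product: 4 (S)-4-[2-(tert-butyldimethylsilyloxy)ethyl]cyclohex-2-en-1-one
Conditions: LiOH (10 mol %), iPrOH, rt
Reagents that add atoms: none
Why: Intramolecular aldol condensation of the methyl ketone onto the aldehyde followed by dehydration closes ring A, and the mild hydroxide in isopropanol is chosen so that the α-stereocentre of the aldehyde should not racemise before cyclisation.

Step 3
Reactants: 4 (S)-4-[2-(tert-butyldimethylsilyloxy)ethyl]cyclohex-2-en-1-one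
Product: 5 trimethylsilyl enol ether of trans-3-methyl-4-[2-(tert-butyldimethylsilyloxy)ethyl]cyclohexanone
Conditions: Me2CuLi, TMSCl, THF, −78 °C; then Et3N
Reagents that add atoms: lithium dimethylcuprate [Li+].C[Cu-]C; chlorotrimethylsilane C[Si](C)(C)Cl
Why: Cuprate 1,4-addition with in situ silyl trapping gives the regiodefined silyl enol ether, the methyl group expected to enter anti to the C10 arm although this centre is erased in the next step.

Step 4
Reactants: 5 trimethylsilyl enol ether of trans-3-methyl-4-[2-(tert-butyldimethylsilyloxy)ethyl]cyclohexanone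
Product: 6 (S)-3-methyl-4-[2-(tert-butyldimethylsilyloxy)ethyl]cyclohex-2-en-1-one
Conditions: Pd(OAc)2 (10 mol %), O2 (1 atm), DMSO, rt
Reagents that add atoms: none
Why: Saegusa–Ito dehydrogenation of the regiodefined silyl enol ether restores the enone with the new methyl group on the β-carbon (C5), leaving the C10 centre untouched.

Step 5
Reactants: 6 (S)-3-methyl-4-[2-(tert-butyldimethylsilyloxy)ethyl]cyclohex-2-en-1-one; 7 allylmagnesium bromide
Product: 8 trimethylsilyl enol ether (C3=C4) of the 5α-allyl-5β-methyl ketone with the 10β side arm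
Conditions: allylMgBr, CuBr·SMe2, TMSCl, THF, −78 °C; then Et3N, aq. NaHCO3
Reagents that add atoms: chlorotrimethylsilane C[Si](C)(C)Cl
Why: Chlorosilane-assisted conjugate addition of the allylcopper reagent to the β,β-disubstituted enone, in which axial attack anti to the C10 arm (held pseudoaxial by A(1,2) strain with the C5 methyl) should place the allyl group trans to that arm and so fix the quaternary C5.

Step 6
Reactants: 8 trimethylsilyl enol ether (C3=C4) of the 5α-allyl-5β-methyl ketone with the 10β side arm
Product: 10 4α-methyl ketone (C4 epimer of 11), via lithium enolate 9 (not isolated)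
Conditions: MeLi, THF, 0 °C; then MeI, DMPU, −78 to 0 °C
Reagents that add atoms: iodomethane CI
Why: MeLi cleaves the O–Si bond to release the regiospecific lithium enolate, which is C-methylated at C4 by SN2 reaction with MeI, expected mainly anti to the axial C5 methyl, a configuration that the next step corrects.

Step 7
Reactants: 10 4α-methyl ketone (C4 epimer of 11)
Product: 11 ring A ketone with 4β-methyl, 5β-methyl, 5α-allyl and 10β-[2-(tert-butyldimethylsilyloxy)ethyl]
Conditions: NaOMe (cat.), MeOH, rt
Reagents that add atoms: none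
Why: Base-mediated epimerisation through the enolate should favour the chair with the C4 methyl equatorial and cis to the axial C5 methyl, because the axial epimer meets the axial hydrogens at C2 and C10, while C5 and C10 cannot enolise.

Step 8
Reactants: 11 ring A ketone with 4β-methyl, 5β-methyl, 5α-allyl and 10β-[2-(tert-butyldimethylsilyloxy)ethyl]
Product: 12 corresponding 3α-alcohol (equatorial hydroxyl trans to the C4 methyl)
Conditions: Li, NH3(l)/THF, −78 °C; then NH4Cl
Reagents that add atoms: none
Why: Dissolving-metal reduction of the ketone is thermodynamically controlled and should give the equatorial 3α-alcohol because the axial position at C3 is syn-axial to the C5 methyl, while the isolated alkene and the silyl ether are inert.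

Step 9
Reactants: 12 3α-alcohol
Product: 13 3α-(4-methoxybenzyl) ether of 12
Conditions: NaH, 4-methoxybenzyl chloride, Bu4NI (cat.), DMF, 0 °C to rt
Reagents that add atoms: 4-methoxybenzyl chloride COc1ccc(CCl)cc1
Why: Williamson etherification of the sodium alkoxide protects O3 as an ether that tolerates the Lewis acid, bases and hydrides used later and can be removed oxidatively.

Step 10
Reactants: 13 3α-(4-methoxybenzyl) ether; 14 2-methylbut-2-ene
Product: 15 5α-prenyl compound (allyl converted into 3-methylbut-2-enyl)
Conditions: second-generation Grubbs catalyst RuCl2(=CHPh)(PCy3)(H2IMes) (5 mol %), 2-methylbut-2-ene (excess), CH2Cl2, 40 °C, sealed tube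
Reagents that add atoms: none
Why: Olefin cross-metathesis of the terminal allyl group with excess 2-methylbut-2-ene installs the trisubstituted prenyl double bond, with loss of volatile propene driving the exchange.

Step 11
Reactants: 15 5α-prenyl compound
Product: 16 primary alcohol (10β-(2-hydroxyethyl) arm)
Conditions: Bu4NF, THF, 0 °C to rt
Reagents that add atoms: none
Why: Fluoride-induced cleavage of the primary silyl ether leaves the 4-methoxybenzyl ether and the prenyl group untouched.

Step 12
Reactants: 16 primary alcohol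
Product: 17 ene precursor aldehyde (C8 aldehyde on the C10 arm, C5 prenyl, 3α-(4-methoxybenzyloxy))
Conditions: Dess–Martin periodinane, NaHCO3, CH2Cl2, 0 °C to rt
Reagents that add atoms: none
Why: Dess–Martin oxidation of the primary alcohol gives the aldehyde under buffered conditions that are compatible with the prenyl double bond and the benzylic ether.

Step 13
Reactants: 17 ene precursor aldehyde
Product: 19 3α-(4-methoxybenzyloxy)eremophil-11-en-8β-ol (trans-decalin with 7α-isopropenyl), via chloro(methyl)aluminium alkoxide 18 (not isolated)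
Conditions: Me2AlCl (1.5 equiv), CH2Cl2, −78 to −30 °C; then 1 M HCl, 0 °C
Reagents that add atoms: none
Why: Me2AlCl binds the C8 aldehyde oxygen, C7 of the prenyl double bond attacks C8 and an allylic hydrogen of a C11 methyl group passes to oxygen through a six-membered array in a concerted, asynchronous carbonyl-ene reaction, after which the alcohol–aluminium complex loses methane to give alkoxide 18 and so keeps the medium free of protons that would start Prins-type pathways. The closest known reaction is the Lewis-acid-promoted type 1 cyclisation of citronellal to isopulegol. Ring B (C5–C6–C7–C8–C9–C10) closes through a chair-like six-membered transition state, exo with respect to both the C=O and the C=C bond, spanning the trans-diequatorial C6 and C9 arms of ring A, so the trans ring fusion follows from the existing C5 and C10 centres. C7 is controlled by the axial C5 methyl (C14), which is 1,3-diaxial to C7 in the forming chair and forces the developing isopropenyl group equatorial (7α), whereas C8 should form with its oxygen equatorial (8β), which is immaterial because this centre is reset through the ketone. The step needs face selectivity at C7 and preference for the ene pathway over cationic side reactions; both are secured by the quaternary C5 (which also presses the two arms together), by the electron-rich trisubstituted ene with six allylic hydrogens and by the absence of Lewis-basic groups other than ethers.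

Step 14
Reactants: 19 3α-(4-methoxybenzyloxy)eremophil-11-en-8β-ol
Product: 20 3α-(4-methoxybenzyloxy)eremophil-11-en-8-one
Conditions: Dess–Martin periodinane, NaHCO3, CH2Cl2, 0 °C to rt
Reagents that add atoms: none
Why: Buffered Dess–Martin oxidation gives the β,γ-unsaturated ketone without acid or base strong enough to move the isopropenyl double bond into conjugation, and the equatorial C7 substituent is in any case the stable epimer.

Step 15
Reactants: 20 3α-(4-methoxybenzyloxy)eremophil-11-en-8-one
Product: 22 9α-hydroxy-3α-(4-methoxybenzyloxy)eremophil-11-en-8-one, via potassium enolate 21 (not isolated)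
Conditions: KN(SiMe3)2, THF, −78 °C (ketone added to base); then trans-3-phenyl-2-(phenylsulfonyl)oxaziridine, −78 °C; then AcOH
Reagents that add atoms: trans-3-phenyl-2-(phenylsulfonyl)oxaziridine O=S(=O)(c1ccccc1)N1OC1c1ccccc1
Why: Kinetic deprotonation by the hindered amide should occur at the less substituted C9 methylene, and Davis enolate hydroxylation should deliver oxygen to the α face of C9, anti to the axial C5 methyl that shields the β face, giving the equatorial 9α-alcohol, which is also the more stable epimer.

Step 16
Reactants: 22 9α-hydroxy-3α-(4-methoxybenzyloxy)eremophil-11-en-8-one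
Product: 23 3α-(4-methoxybenzyloxy)eremophil-11-ene-8α,9α-diol
Conditions: LiBH(s-Bu)3 (2.5 equiv), THF, −78 °C; then H2O
Reagents that add atoms: none
Why: In this substrate-controlled ketone reduction the bulky trialkylborohydride (its first equivalent consumed by the free hydroxyl) attacks the C8 carbonyl along the equatorial trajectory, away from the axial hydrogens at C6 and C10, so the new 8α-hydroxyl should be axial and cis to both the 9α-hydroxyl and the 7α-isopropenyl group.

Step 17
Reactants: 23 3α-(4-methoxybenzyloxy)eremophil-11-ene-8α,9α-diol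
Product: 24 8α,9α-O-isopropylidene derivative of 23
Conditions: 2,2-dimethoxypropane, PPTS (cat.), CH2Cl2, rt
Reagents that add atoms: 2,2-dimethoxypropane COC(C)(C)OC
Why: Acid-catalysed transacetalisation of the cis (axial/equatorial) 1,2-diol forms the five-membered acetonide, which masks both hydroxyls during acylation and olefination.

Step 18
Reactants: 24 8α,9α-O-isopropylidene 3α-(4-methoxybenzyl) ether
Product: 25 8α,9α-(isopropylidenedioxy)eremophil-11-en-3α-ol
Conditions: DDQ, CH2Cl2/pH 7 buffer (10:1), 0 °C
Reagents that add atoms: none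
Why: DDQ oxidises the electron-rich benzylic ether to an oxocarbenium ion that water hydrolyses, releasing the C3 alcohol while the acetonide and the isopropenyl group should remain intact.

Step 19
Reactants: 25 8α,9α-(isopropylidenedioxy)eremophil-11-en-3α-ol; 26 bromoacetyl bromide
Product: 27 3α-bromoacetate of 25
Conditions: pyridine, CH2Cl2, 0 °C
Reagents that add atoms: none
Why: O-Acylation of the equatorial secondary alcohol by the acid bromide, with pyridine as acid scavenger to protect the acetonide, introduces C1′–C2′ with a displaceable bromide.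

Step 20
Reactants: 27 3α-bromoacetate
Product: 28 3α-[(diphenoxyphosphoryl)acetate] of the decalin acetonide
Conditions: (PhO)2P(O)H, Et3N, CH2Cl2, 0 °C to rt
Reagents that add atoms: diphenyl phosphite O=[PH](Oc1ccccc1)Oc1ccccc1
Why: Michaelis–Becker-type P-alkylation, in which the amine-generated phosphite anion displaces the α-bromide, gives the diaryl phosphonoacetate needed for a Z-selective olefination.

Step 21
Reactants: 29 (R)-butane-1,2-diol
Product: 30 (R)-1-(tert-butyldimethylsilyloxy)butan-2-ol
Conditions: TBSCl (1.05 equiv), imidazole, CH2Cl2, 0 °C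
Reagents that add atoms: tert-butyldimethylsilyl chloride CC(C)(C)[Si](C)(C)Cl
Why: Silylation distinguishes the primary from the secondary hydroxyl on steric grounds and leaves the stereocentre untouched.

Step 22
Reactants: 30 (R)-1-(tert-butyldimethylsilyloxy)butan-2-ol; 31 angelic acid
Product: 33 (R)-1-(tert-butyldimethylsilyloxy)butan-2-yl angelate, via mixed anhydride 32 (not isolated)
Conditions: 31, 2,4,6-trichlorobenzoyl chloride, Et3N, toluene, rt; then 30, 80 °C (no DMAP)
Reagents that add atoms: none
Why: Yamaguchi-type esterification through the mixed anhydride acylates the secondary alcohol at the angeloyl carbonyl (the other carbonyl is shielded by two ortho chlorines), and omitting DMAP should avoid Z-to-E isomerisation to the tiglate.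

Step 23
Reactants: 33 (R)-1-(tert-butyldimethylsilyloxy)butan-2-yl angelate
Product: 34 (R)-1-hydroxybutan-2-yl angelate
Conditions: HF·pyridine, THF/pyridine, 0 °C to rt
Reagents that add atoms: none
Why: Desilylation under mildly acidic fluoride conditions should suppress the 1,2-acyl migration to the primary oxygen that basic fluoride would promote.

Step 24
Reactants: 34 (R)-1-hydroxybutan-2-yl angelate
Product: 35 (R)-2-(angeloyloxy)butanal
Conditions: Dess–Martin periodinane, NaHCO3, CH2Cl2, 0 °C; used crude at once
Reagents that add atoms: none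
Why: Buffered Dess–Martin oxidation gives the α-acyloxy aldehyde without enolisation, and immediate use protects the C4′ stereocentre.

Step 25
Reactants: 28 3α-[(diphenoxyphosphoryl)acetate]; 35 (R)-2-(angeloyloxy)butanal
Product: 37 3α-[(2Z,4R)-4-(angeloyloxy)hex-2-enoyloxy]-8α,9α-(isopropylidenedioxy)eremophil-11-ene, via sodium phosphonate carbanion 36 (not isolated)
Conditions: NaH, THF, 0 °C; then 35, −78 °C
Reagents that add atoms: none
Why: Horner–Wadsworth–Emmons olefination with a diaryl phosphonate (Ando variant), in which the electron-poor aryloxy groups speed collapse of the kinetically formed syn oxaphosphetane so that the (Z)-enoate should predominate, while the low temperature limits epimerisation at C4′.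

Step 26
Reactants: 37 3α-[(2Z,4R)-4-(angeloyloxy)hex-2-enoyloxy]-8α,9α-(isopropylidenedioxy)eremophil-11-ene
Product: 38 CNP0382739.1
Conditions: AcOH/H2O/THF (3:1:1), 40 °C
Reagents that add atoms: none
Why: Mild acid-catalysed hydrolysis of the cyclic acetal releases the 8α,9α-diol, and the two esters, both Z double bonds and the isopropenyl group should survive aqueous acetic acid at this temperature.

**Compound list**
1 | 4-(tert-butyldimethylsilyloxy)butanal | O=CCCCO[Si](C)(C)C(C)(C)C | starting material
2 | methyl vinyl ketone (but-3-en-2-one) | C=CC(C)=O | starting material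
3 | (S)-2-[2-(tert-butyldimethylsilyloxy)ethyl]-5-oxohexanal | O=C[C@H](CCO[Si](C)(C)C(C)(C)C)CCC(C)=O | intermediate
4 | (S)-4-[2-(tert-butyldimethylsilyloxy)ethyl]cyclohex-2-en-1-one | O=C1C=C[C@H](CCO[Si](C)(C)C(C)(C)C)CC1 | intermediate
5 | 1-(trimethylsilyloxy)-3-methyl-4-[2-(tert-butyldimethylsilyloxy)ethyl]cyclohex-1-ene, methyl trans to the side arm | C[Si](C)(C)OC1=C[C@@H](C)[C@H](CCO[Si](C)(C)C(C)(C)C)CC1 | intermediate
6 | (S)-3-methyl-4-[2-(tert-butyldimethylsilyloxy)ethyl]cyclohex-2-en-1-one | O=C1C=C(C)[C@H](CCO[Si](C)(C)C(C)(C)C)CC1 | intermediate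
7 | allylmagnesium bromide | C=CC[Mg]Br | starting material
8 | 3-allyl-3-methyl-4-[2-(tert-butyldimethylsilyloxy)ethyl]-1-(trimethylsilyloxy)cyclohex-1-ene, allyl trans and methyl cis to the side arm | C=CC[C@]1(C)C=C(O[Si](C)(C)C)CC[C@H]1CCO[Si](C)(C)C(C)(C)C | intermediate
9 | lithium enolate corresponding to 8 | C=CC[C@]1(C)C=C(O[Li])CC[C@H]1CCO[Si](C)(C)C(C)(C)C | intermediate
10 | 3-allyl-2,3-dimethyl-4-[2-(tert-butyldimethylsilyloxy)ethyl]cyclohexan-1-one, C2 methyl trans to C3 methyl (4α-methyl epimer) | C=CC[C@]1(C)[C@H](C)C(=O)CC[C@H]1CCO[Si](C)(C)C(C)(C)C | intermediate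
11 | 3-allyl-2,3-dimethyl-4-[2-(tert-butyldimethylsilyloxy)ethyl]cyclohexan-1-one, both methyls cis to the side arm, allyl trans to it (4β,5β-dimethyl) | C=CC[C@]1(C)[C@@H](C)C(=O)CC[C@H]1CCO[Si](C)(C)C(C)(C)C | intermediate
12 | corresponding cyclohexan-1-ol, hydroxyl trans to the C2 methyl (3α-OH, equatorial) | C=CC[C@]1(C)[C@@H](C)[C@H](O)CC[C@H]1CCO[Si](C)(C)C(C)(C)C | intermediate
13 | 3α-(4-methoxybenzyl) ether of 12 | C=CC[C@]1(C)[C@@H](C)[C@H](OCc2ccc(OC)cc2)CC[C@H]1CCO[Si](C)(C)C(C)(C)C | intermediate
14 | 2-methylbut-2-ene | CC=C(C)C | starting material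
15 | 5α-(3-methylbut-2-enyl) analogue of 13 | CC(C)=CC[C@]1(C)[C@@H](C)[C@H](OCc2ccc(OC)cc2)CC[C@H]1CCO[Si](C)(C)C(C)(C)C | intermediate
16 | primary alcohol from 15 (10β-(2-hydroxyethyl) arm) | CC(C)=CC[C@]1(C)[C@@H](C)[C@H](OCc2ccc(OC)cc2)CC[C@H]1CCO | intermediate
17 | aldehyde from 16 (10β-(2-oxoethyl) arm, 5α-prenyl, 3α-(4-methoxybenzyloxy), 4β,5β-dimethyl) | CC(C)=CC[C@]1(C)[C@@H](C)[C@H](OCc2ccc(OC)cc2)CC[C@H]1CC=O | intermediate
18 | chloro(methyl)aluminium 8β-alkoxide of 19 | C=C(C)[C@@H]1C[C@]2(C)[C@@H](C)[C@H](OCc3ccc(OC)cc3)CC[C@H]2C[C@H]1O[Al](C)Cl | intermediate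
19 | 3α-(4-methoxybenzyloxy)eremophil-11-en-8β-ol (trans-decalin, 4β,5β-dimethyl, 7α-isopropenyl, 10α-H) | C=C(C)[C@@H]1C[C@]2(C)[C@@H](C)[C@H](OCc3ccc(OC)cc3)CC[C@H]2C[C@H]1O | intermediate
20 | 3α-(4-methoxybenzyloxy)eremophil-11-en-8-one | C=C(C)[C@@H]1C[C@]2(C)[C@@H](C)[C@H](OCc3ccc(OC)cc3)CC[C@H]2CC1=O | intermediate
21 | potassium C8=C9 enolate of 20 | C=C(C)[C@@H]1C[C@]2(C)[C@@H](C)[C@H](OCc3ccc(OC)cc3)CC[C@H]2C=C1O[K] | intermediate
22 | 9α-hydroxy-3α-(4-methoxybenzyloxy)eremophil-11-en-8-one | C=C(C)[C@@H]1C[C@]2(C)[C@@H](C)[C@H](OCc3ccc(OC)cc3)CC[C@H]2[C@H](O)C1=O | intermediate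
23 | 3α-(4-methoxybenzyloxy)eremophil-11-ene-8α,9α-diol | C=C(C)[C@@H]1C[C@]2(C)[C@@H](C)[C@H](OCc3ccc(OC)cc3)CC[C@H]2[C@H](O)[C@@H]1O | intermediate
24 | 8α,9α-(isopropylidenedioxy)-3α-(4-methoxybenzyloxy)eremophil-11-ene | C=C(C)[C@@H]1C[C@]2(C)[C@@H](C)[C@H](OCc4ccc(OC)cc4)CC[C@H]2[C@@H]3OC(C)(C)O[C@H]13 | intermediate
25 | 8α,9α-(isopropylidenedioxy)eremophil-11-en-3α-ol | C=C(C)[C@@H]1C[C@]2(C)[C@@H](C)[C@H](O)CC[C@H]2[C@@H]3OC(C)(C)O[C@H]13 | intermediate
26 | bromoacetyl bromide | O=C(Br)CBr | starting material
27 | 3α-bromoacetate of 25 | C=C(C)[C@@H]1C[C@]2(C)[C@@H](C)[C@H](OC(=O)CBr)CC[C@H]2[C@@H]3OC(C)(C)O[C@H]13 | intermediate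
28 | 3α-[(diphenoxyphosphoryl)acetate] of 25 | C=C(C)[C@@H]1C[C@]2(C)[C@@H](C)[C@H](OC(=O)CP(=O)(Oc4ccccc4)Oc5ccccc5)CC[C@H]2[C@@H]3OC(C)(C)O[C@H]13 | intermediate
29 | (R)-butane-1,2-diol | CC[C@@H](O)CO | starting material
30 | (R)-1-(tert-butyldimethylsilyloxy)butan-2-ol | CC[C@@H](O)CO[Si](C)(C)C(C)(C)C | intermediate
31 | angelic acid, (Z)-2-methylbut-2-enoic acid | C/C=C(/C)C(=O)O | starting material
32 | angelic 2,4,6-trichlorobenzoic anhydride | C/C=C(/C)C(=O)OC(=O)c1c(Cl)cc(Cl)cc1Cl | intermediate
33 | (R)-1-(tert-butyldimethylsilyloxy)butan-2-yl angelate | CC[C@@H](OC(=O)/C(C)=C\C)CO[Si](C)(C)C(C)(C)C | intermediate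
34 | (R)-1-hydroxybutan-2-yl angelate | CC[C@@H](OC(=O)/C(C)=C\C)CO | intermediate
35 | (R)-2-(angeloyloxy)butanal | CC[C@@H](OC(=O)/C(C)=C\C)C=O | intermediate
36 | sodium salt of the C2′ carbanion of 28 | [Na+].C=C(C)[C@@H]1C[C@]2(C)[C@@H](C)[C@H](OC(=O)[CH-]P(=O)(Oc4ccccc4)Oc5ccccc5)CC[C@H]2[C@@H]3OC(C)(C)O[C@H]13 | intermediate
37 | 3α-[(2Z,4R)-4-(angeloyloxy)hex-2-enoyloxy]-8α,9α-(isopropylidenedioxy)eremophil-11-ene | C=C(C)[C@@H]1C[C@]2(C)[C@@H](C)[C@H](OC(=O)/C=C\[C@@H](CC)OC(=O)/C(C)=C\C)CC[C@H]2[C@@H]3OC(C)(C)O[C@H]13 | intermediate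
38 | CNP0382739.1, 3α-[(2Z,4R)-4-(angeloyloxy)hex-2-enoyloxy]eremophil-11-ene-8α,9α-diol | C=C(C)[C@@H]1C[C@]2(C)[C@@H](C)[C@H](OC(=O)/C=C\[C@@H](CC)OC(=O)/C(C)=C\C)CC[C@H]2[C@H](O)[C@@H]1O | target

**Step count and risks**

Total steps: 26. Longest linear sequence: 22 steps (steps 1 to 20, then 25 and 26); the side-chain aldehyde takes 4 steps (21 to 24).

Steps most likely to fail:

1. Step 15. The base may abstract the C7 methine proton, which is both α to the carbonyl and allylic, instead of a C9 methylene proton; this would lead to oxidation at C7 or to migration of the C11=C12 double bond into conjugation. The fallback sets out from aldehyde 17 and comes back at diol 23, placing the C9 oxygen before ring closure under catalyst control so that no ketone enolate is needed. α-Benzoyloxylation of 17 with dibenzoyl peroxide and (S)-2-(triphenylmethyl)pyrrolidine (hydroquinone, THF, 0 °C) should give the (9S)-9-benzoyloxy aldehyde F1. Ene closure with Me2AlCl as in step 13 should give the 9α-benzoyloxy-8β-ol F2, and Dess–Martin oxidation the 9α-benzoyloxy-8-ketone F3. LiBH(s-Bu)3 at −78 °C should then give the 8α-alcohol F4, and K2CO3 in MeOH should remove the benzoate to give 23.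

2. Step 25. The olefination may give an insufficient Z preference, and the basic medium may epimerise or deacylate the α-acyloxy aldehyde. The fallback sets out from alcohol 25 and comes back at 37, making the Z double bond by alkyne semi-reduction and the C4′ centre by catalyst control. Esterification of 25 with propiolic acid (N,N′-dicyclohexylcarbodiimide, DMAP cat., CH2Cl2, −20 °C) should give the 3α-propiolate F5. ZnMe2-mediated enantioselective addition of this alkynoate to propanal, with 2,6-bis{[2-(hydroxydiphenylmethyl)pyrrolidin-1-yl]methyl}-4-methylphenol as ligand (the enantiomer that leads to the R carbinol), should give the (4′R)-4′-hydroxyhex-2′-ynoate F6. Angeloylation as in step 22 should give the 4′-angeloyloxy ynoate F7. Semi-hydrogenation over Pd on CaCO3 poisoned with Pb(OAc)2 (quinoline, H2, EtOAc) should then give 37 by syn addition of hydrogen.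

3. Step 7. The equilibrium between the C4 epimers may not lie far enough on the side of the equatorial methyl, since the two differ by roughly one gauche interaction, leaving a mixture. The fallback sets out from silyl enol ether 8 and comes back at ketone 11, setting C4 by kinetic protonation instead. MeLi followed by dimethyl(methylidene)ammonium iodide should give the C4 dimethylaminomethyl ketone F8; quaternisation with MeI and elimination with NaHCO3 should give the 4-methylene ketone F9. Conjugate reduction with LiBH(s-Bu)3 at −78 °C and protonation of the resulting enolate with 2,6-di-tert-butyl-4-methylphenol, axially from the α face anti to the axial C5 methyl, should give 11.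

Further compounds
F1 | step 15 | (9S)-9-benzoyloxy derivative of aldehyde 17 | CC(C)=CC[C@]1(C)[C@@H](C)[C@H](OCc2ccc(OC)cc2)CC[C@H]1[C@H](OC(=O)c3ccccc3)C=O
F2 | step 15 | 9α-benzoyloxy-3α-(4-methoxybenzyloxy)eremophil-11-en-8β-ol | C=C(C)[C@@H]1C[C@]2(C)[C@@H](C)[C@H](OCc3ccc(OC)cc3)CC[C@H]2[C@H](OC(=O)c4ccccc4)[C@H]1O
F3 | step 15 | 9α-benzoyloxy-3α-(4-methoxybenzyloxy)eremophil-11-en-8-one | C=C(C)[C@@H]1C[C@]2(C)[C@@H](C)[C@H](OCc3ccc(OC)cc3)CC[C@H]2[C@H](OC(=O)c4ccccc4)C1=O
F4 | step 15 | 9α-benzoyloxy-3α-(4-methoxybenzyloxy)eremophil-11-en-8α-ol | C=C(C)[C@@H]1C[C@]2(C)[C@@H](C)[C@H](OCc3ccc(OC)cc3)CC[C@H]2[C@H](OC(=O)c4ccccc4)[C@@H]1O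
F5 | step 25 | 3α-propiolate of 25 | C=C(C)[C@@H]1C[C@]2(C)[C@@H](C)[C@H](OC(=O)C#C)CC[C@H]2[C@@H]3OC(C)(C)O[C@H]13
F6 | step 25 | 3α-[(4R)-4-hydroxyhex-2-ynoate] of 25 | C=C(C)[C@@H]1C[C@]2(C)[C@@H](C)[C@H](OC(=O)C#C[C@@H](CC)O)CC[C@H]2[C@@H]3OC(C)(C)O[C@H]13
F7 | step 25 | 3α-[(4R)-4-(angeloyloxy)hex-2-ynoate] of 25 | C=C(C)[C@@H]1C[C@]2(C)[C@@H](C)[C@H](OC(=O)C#C[C@@H](CC)OC(=O)/C(C)=C\C)CC[C@H]2[C@@H]3OC(C)(C)O[C@H]13
F8 | step 7 | 4-(dimethylaminomethyl) analogue of ketone 10 (drawn as the 4α epimer; the centre is erased in the next operation) | C=CC[C@]1(C)[C@H](CN(C)C)C(=O)CC[C@H]1CCO[Si](C)(C)C(C)(C)C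
F9 | step 7 | 4-methylene ketone (3-allyl-3-methyl-2-methylidene-4-[2-(tert-butyldimethylsilyloxy)ethyl]cyclohexan-1-one) | C=CC[C@]1(C)C(=C)C(=O)CC[C@H]1CCO[Si](C)(C)C(C)(C)C
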